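The target is disconnected across both rings to an acyclic trienenitrile whose last alkene (C8=C9, labdane numbering, defined below) bears a methoxymethyl group on C8. One enantioselective bromonium transfer to the terminal alkene triggers a cation–olefin cascade: ring A closes first (C4–C5), ring B last (C9–C10), and the C8 cation collapses by a 1,2-hydride shift from the CH2OMe carbon (C14) to a C8 aldehyde. The step exploits the axial C9 side chain between the quaternary C8 and C10 of ring B: the C8=C9 geometry (C7 cis to C11) is translated into 9β-H, while C3, C5 and C10 are relayed from the catalyst-set bromonium. Enolate methylation, methylenation and MeLi addition to the nitrile complete the target.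

Key step: step 6

Remark: labdane-type numbering is used (ring A = C1–C5/C10 with C3–Br and C4 gem-dimethyl; ring B = C5–C10; C11–C12–C13(=O)–C16 on C9; C14=C15 vinyl and C17 methyl on C8; C20 methyl on C10; the target is 3β-Br, 5α-H, 10β-Me, 9β-H, 8α-Me, 8β-vinyl), and it is assumed that the catalyst antipode giving the 3S bromide is identified on a model polyene.

Step 1
Reactants: 1 geranyl bromide; 2 propyne; 3 methyl chloroformate
Product: 5 methyl (6E)-7,11-dimethyldodeca-6,10-dien-2-ynoate, via lithium enynide 4 (not isolated)
Conditions: 2, n-BuLi (2.1 equiv), TMEDA, THF/hexane, −78 → 0 °C; 1, −78 → 0 °C; then 3, −78 °C → rt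
Reagents that add atoms: none
Why: Sequential alkylation/acylation of 1,3-dilithiopropyne: the sp3 carbanion is alkylated by the allylic bromide (SN2, E alkene untouched) and the remaining lithium acetylide 4 is C-acylated by the chloroformate; no stereocentre is formed.

Step 2
Reactants: 5 methyl (6E)-7,11-dimethyldodeca-6,10-dien-2-ynoate; 6 tributyl(methoxymethyl)stannane
Product: 7 methyl (2E,6E)-3-(methoxymethyl)-7,11-dimethyldodeca-2,6,10-trienoate
Conditions: 6, n-BuLi, THF, −78 °C; CuBr·SMe2 (0.5 equiv per Li), −78 °C; then 5, −78 °C; MeOH/aq. NH4Cl quench at −78 °C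
Reagents that add atoms: none
Why: syn-Carbocupration (conjugate addition of a Gilman-type α-alkoxymethyl cuprate, made by Sn–Li exchange, to a 2-ynoate) at −78 °C places MeOCH2 and H cis, so the C4 chain is cis to the ester; this alkene geometry later sets C9.

Step 3
Reactants: 7 methyl (2E,6E)-3-(methoxymethyl)-7,11-dimethyldodeca-2,6,10-trienoate
Product: 8 (2E,6E)-3-(methoxymethyl)-7,11-dimethyldodeca-2,6,10-trien-1-ol
Conditions: DIBAL-H (2.5 equiv), CH2Cl2, −78 °C; Rochelle salt work-up
Reagents that add atoms: none
Why: DIBAL-H 1,2-reduction of the enoate to the allylic alcohol, which leaves the trisubstituted alkene geometry untouched.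

Step 4
Reactants: 8 (2E,6E)-3-(methoxymethyl)-7,11-dimethyldodeca-2,6,10-trien-1-ol
Product: 9 (2E,6E)-1-bromo-3-(methoxymethyl)-7,11-dimethyldodeca-2,6,10-triene
Conditions: CBr4, PPh3, CH2Cl2, −20 → 0 °C
Reagents that add atoms: carbon tetrabromide BrC(Br)(Br)Br
Why: Appel bromination of the primary allylic alcohol under neutral conditions should retain the alkene geometry.

Step 5
Reactants: 9 (2E,6E)-1-bromo-3-(methoxymethyl)-7,11-dimethyldodeca-2,6,10-triene; 10 acetonitrile
Product: 11 (4E,8E)-5-(methoxymethyl)-9,13-dimethyltetradeca-4,8,12-trienenitrile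
Conditions: 10, n-BuLi, THF, −78 °C (LiCH2CN, 3 equiv); then 9, −78 → −40 °C
Reagents that add atoms: none
Why: SN2 alkylation of lithioacetonitrile by the primary allylic bromide (SN2′ at the fully substituted γ-carbon is disfavoured), the classical cyanomethyl chain extension; the nitrile is a non-nucleophilic mask of the methyl ketone.

Step 6
Reactants: 11 (4E,8E)-5-(methoxymethyl)-9,13-dimethyltetradeca-4,8,12-trienenitrile
Product: 14 3-[(1R,2S,4aR,6S,8aR)-6-bromo-2-formyl-5,5,8a-trimethyldecahydronaphthalen-1-yl]propanenitrile, via monocyclic bromodiene 12 (not isolated), via bicyclic methoxycarbenium ion 13 (not isolated)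
Conditions: DBDMH (1.1 equiv), chiral BINOL-derived thiophosphoramide (10 mol%), PhMe/CH2Cl2, −90 °C; then ClSO3H (3 equiv), i-PrNO2, −78 °C; aq. NaHCO3
Reagents that add atoms: 1,3-dibromo-5,5-dimethylhydantoin CC1(C)N(Br)C(=O)N(Br)C1=O; water O
Why: Proposed new method: the chiral Lewis base transfers Br+ to one face of the terminal C3=C4 alkene, the bromonium is opened anti by C5 (6-endo, chair, ring A), and after acid re-ionisation of any monocyclic alkene 12 the C10 cation is attacked by C9 (6-endo-trig, chair, ring B); the resulting C8 cation is quenched by a 1,2-hydride shift from C14 to give methoxycarbenium ion 13, which is hydrolysed to the aldehyde on work-up. The closest known reaction types are the Lewis-base-catalysed enantioselective bromo-polyene cyclisation completed with ClSO3H and cation–olefin cyclisations terminated by a pinacol-type 1,2-shift (Prins–pinacol type, and the pinacol rearrangement of tertiary/primary glycol derivatives to aldehydes); the new element is their combination with hydride as the migrating group. C3 is set by the catalyst, and C5 and C10 follow from anti addition across the E C5=C10 alkene in a chair (trans-decalin, equatorial Br). C9 follows from the C8=C9 geometry: C11 is cis to C7 and so becomes axial (α, anti to the C10 methyl), while C8 (mainly 8β-CHO) is not controlled here and is reset in step 7. The step needs bromination of the terminal alkene only, which the inductive deactivation of the C8=C9 alkene by its CH2OMe group should secure. It also needs ring B closure and the hydride shift to outrun loss of the C9 proton or ionisation of the allylic ether; this is favoured by the strongly exothermic formation of 13, and proton loss from C14 would give the enol ether and hence the same aldehyde.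

Step 7
Reactants: 14 3-[(1R,2S,4aR,6S,8aR)-6-bromo-2-formyl-5,5,8a-trimethyldecahydronaphthalen-1-yl]propanenitrile
Product: 15 3-[(1S,2S,4aR,6S,8aR)-6-bromo-2-formyl-2,5,5,8a-tetramethyldecahydronaphthalen-1-yl]propanenitrile
Conditions: MeI (5 equiv), t-BuOK (1.2 equiv, added last), THF, −40 → 0 °C
Reagents that add atoms: iodomethane CI
Why: C-alkylation of the exocyclic potassium aldehyde enolate: MeI should enter from the α face because the β face is blocked by the syn-axial C10 methyl and ring carbons C6/C10, giving 8α-Me/8β-CHO; the nitrile α-H is far less acidic and the equatorial C3–Br has no antiperiplanar H for E2.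

Step 8
Reactants: 15 3-[(1S,2S,4aR,6S,8aR)-6-bromo-2-formyl-2,5,5,8a-tetramethyldecahydronaphthalen-1-yl]propanenitrile
Product: 16 3-[(1R,2R,4aR,6S,8aR)-6-bromo-2-ethenyl-2,5,5,8a-tetramethyldecahydronaphthalen-1-yl]propanenitrile
Conditions: Ph3PCH3Br, t-BuOK, THF, 0 °C → rt
Reagents that add atoms: methyltriphenylphosphonium bromide C[P+](c1ccccc1)(c1ccccc1)c1ccccc1.[Br-]
Why: Wittig methylenation of the non-enolisable neopentyl aldehyde; no stereocentre is touched.

Step 9
Reactants: 16 3-[(1R,2R,4aR,6S,8aR)-6-bromo-2-ethenyl-2,5,5,8a-tetramethyldecahydronaphthalen-1-yl]propanenitrile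
Product: 18 4-[(1R,2R,4aR,6S,8aR)-6-bromo-2-ethenyl-2,5,5,8a-tetramethyldecahydronaphthalen-1-yl]butan-2-one (CNP0189852.2), via lithium ketimide 17 (not isolated)
Conditions: MeLi (2.5 equiv), Et2O, −78 → 0 °C; then 1 M aq. HCl, THF, 0 °C → rt
Reagents that add atoms: methyllithium [Li]C; water O
Why: Addition of MeLi to the nitrile gives lithium ketimide 17, which is hydrolysed to the methyl ketone on acidic work-up (ketone synthesis from nitriles); the hindered equatorial secondary bromide and the vinyl group should be inert.

Compound list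
1 | geranyl bromide, (2E)-1-bromo-3,7-dimethylocta-2,6-diene | BrC/C=C(\C)CCC=C(C)C | starting material
2 | propyne | CC#C | starting material
3 | methyl chloroformate | COC(=O)Cl | starting material
4 | lithium (5E)-6,10-dimethylundeca-5,9-dien-1-yn-1-ide | [Li]C#CCC/C=C(\C)CCC=C(C)C | intermediate
5 | methyl (6E)-7,11-dimethyldodeca-6,10-dien-2-ynoate | COC(=O)C#CCC/C=C(\C)CCC=C(C)C | intermediate
6 | tributyl(methoxymethyl)stannane | CCCC[Sn](CCCC)(CCCC)COC | starting material
7 | methyl (2E,6E)-3-(methoxymethyl)-7,11-dimethyldodeca-2,6,10-trienoate (chain cis to ester) | COC(=O)/C=C(/COC)CC/C=C(\C)CCC=C(C)C | intermediate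
8 | (2E,6E)-3-(methoxymethyl)-7,11-dimethyldodeca-2,6,10-trien-1-ol | OC/C=C(/COC)CC/C=C(\C)CCC=C(C)C | intermediate
9 | (2E,6E)-1-bromo-3-(methoxymethyl)-7,11-dimethyldodeca-2,6,10-triene | BrC/C=C(/COC)CC/C=C(\C)CCC=C(C)C | intermediate
10 | acetonitrile | CC#N | starting material
11 | (4E,8E)-5-(methoxymethyl)-9,13-dimethyltetradeca-4,8,12-trienenitrile | N#CCC/C=C(/COC)CC/C=C(\C)CCC=C(C)C | intermediate
12 | (4E)-7-[(1R,3S)-3-bromo-2,2-dimethyl-6-methylidenecyclohexyl]-5-(methoxymethyl)hept-4-enenitrile (exocyclic isomer shown; the endocyclic alkene isomer converges) | C=C1CC[C@H](Br)C(C)(C)[C@@H]1CC/C(COC)=C\CCC#N | intermediate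
13 | bicyclic O-methyl oxocarbenium ion of 14 (3β-Br, 5α-H, 10β-Me, 9α-CH2CH2CN, 8β-CH=O+Me) | C[O+]=C[C@H]1CC[C@H]2C(C)(C)[C@@H](Br)CC[C@]2(C)[C@@H]1CCC#N | intermediate
14 | 3-[(1R,2S,4aR,6S,8aR)-6-bromo-2-formyl-5,5,8a-trimethyldecahydronaphthalen-1-yl]propanenitrile (3β-Br, 9α-chain, 8β-CHO; the C8 epimer serves equally) | O=C[C@H]1CC[C@H]2C(C)(C)[C@@H](Br)CC[C@]2(C)[C@@H]1CCC#N | intermediate
15 | 3-[(1S,2S,4aR,6S,8aR)-6-bromo-2-formyl-2,5,5,8a-tetramethyldecahydronaphthalen-1-yl]propanenitrile (8α-Me, 8β-CHO) | O=C[C@@]1(C)CC[C@H]2C(C)(C)[C@@H](Br)CC[C@]2(C)[C@@H]1CCC#N | intermediate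
16 | 3-[(1R,2R,4aR,6S,8aR)-6-bromo-2-ethenyl-2,5,5,8a-tetramethyldecahydronaphthalen-1-yl]propanenitrile | C=C[C@@]1(C)CC[C@H]2C(C)(C)[C@@H](Br)CC[C@]2(C)[C@@H]1CCC#N | intermediate
17 | N-lithio ketimine of 18 | C=C[C@@]1(C)CC[C@H]2C(C)(C)[C@@H](Br)CC[C@]2(C)[C@@H]1CCC(C)=N[Li] | intermediate
18 | 4-[(1R,2R,4aR,6S,8aR)-6-bromo-2-ethenyl-2,5,5,8a-tetramethyldecahydronaphthalen-1-yl]butan-2-one | C=C[C@@]1(C)CC[C@H]2C(C)(C)[C@@H](Br)CC[C@]2(C)[C@@H]1CCC(C)=O | target

Total step count: 9. Longest linear sequence: 9 steps (from geranyl bromide 1).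

Steps most likely to fail

Step 6 (Proposed new method). What may go wrong: bromonium transfer to an internal alkene; proton loss after ring A without closure of ring B because the CH2OMe-bearing alkene is too poor a nucleophile; acid ionisation of the allylic ether; or loss of the C9 proton from the C8 cation (scrambling C9) in place of the hydride shift. The fallback uses known chemistry and reverses the polarity of the ring B closure. Setting out from 11, DDQ in wet CH2Cl2 should oxidise the allylic methyl ether (the oxidative cleavage used for prenyl-type ethers) to the enal (4E,8E)-5-formyl-9,13-dimethyltetradeca-4,8,12-trienenitrile F1. The same Lewis-base-catalysed bromination is then a plain bromo-monocyclisation ended by proton loss, because the enal alkene is inert to cations, and should give the monocyclic bromo enal (4E)-7-[(1R,3S)-3-bromo-2,2-dimethyl-6-methylidenecyclohexyl]-5-formylhept-4-enenitrile F2. Fe(acac)3/PhSiH3 in EtOH then transfers a hydrogen atom to the ring alkene, and the C10 tertiary radical adds 6-endo to the enal β-carbon C9 (MHAT-initiated Giese cyclisation), closing ring B. Reduction and protonation of the α-formyl radical should give aldehyde 14, where the route is rejoined.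

Step 7. What may go wrong: approach of MeI syn to the C10 methyl (wrong C8 configuration), or O-methylation of the hindered enolate. Fallback by a cyclopropanation/ring-opening methylation instead of enolate alkylation: setting out from 14, TMSOTf/Et3N should give the trimethylsilyl enol ether of 14 (exocyclic C8=C14) F3. Furukawa-modified Simmons–Smith cyclopropanation (Et2Zn, CH2I2), a concerted addition that is more sensitive to the shielding by the angular methyl, should give the spiro siloxycyclopropane F4 with the new CH2 on the α face. Acid (HCl, aq. THF) then opens the less substituted cyclopropane bond to the α-methyl aldehyde 15, where the route is rejoined.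

Step 2. What may go wrong: loss of alkene geometry by equilibration of the alkenylcuprate through its allenoate above −78 °C, or decomposition of the α-alkoxymethyl cuprate before it adds. Fallback by stereoretentive cross-coupling: setting out from 1, alkylation of the dianion of methyl acetoacetate (NaH, then n-BuLi) should give the β-keto ester methyl (6E)-7,11-dimethyl-3-oxododeca-6,10-dienoate F5. E-selective enol triflation (Tf2O, aq. Me4NOH, hexane) should give methyl (2E,6E)-7,11-dimethyl-3-(trifluoromethanesulfonyloxy)dodeca-2,6,10-trienoate F6. Stille coupling of F6 with stannane 6 (Pd(PPh3)4, CuI, LiCl, DMF) with retention of geometry should give 7, where the route is rejoined.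

Further compounds
F1 | step 6 | (4E,8E)-5-formyl-9,13-dimethyltetradeca-4,8,12-trienenitrile | N#CCC/C=C(/C=O)CC/C=C(\C)CCC=C(C)C
F2 | step 6 | (4E)-7-[(1R,3S)-3-bromo-2,2-dimethyl-6-methylidenecyclohexyl]-5-formylhept-4-enenitrile | C=C1CC[C@H](Br)C(C)(C)[C@@H]1CC/C(C=O)=C\CCC#N
F3 | step 7 | trimethylsilyl enol ether of 14 (exocyclic C8=C14) | C[Si](C)(C)OC=C1CC[C@H]2C(C)(C)[C@@H](Br)CC[C@]2(C)[C@@H]1CCC#N
F4 | step 7 | spiro siloxycyclopropane at C8 (new CH2 on the α face) | C[Si](C)(C)OC3C[C@@]34CC[C@H]5C(C)(C)[C@@H](Br)CC[C@]5(C)[C@@H]4CCC#N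
F5 | step 2 | methyl (6E)-7,11-dimethyl-3-oxododeca-6,10-dienoate | COC(=O)CC(=O)CC/C=C(\C)CCC=C(C)C
F6 | step 2 | methyl (2E,6E)-7,11-dimethyl-3-(trifluoromethanesulfonyloxy)dodeca-2,6,10-trienoate | COC(=O)/C=C(/OS(=O)(=O)C(F)(F)F)CC/C=C(\C)CCC=C(C)C
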